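(All runs were computed on assumed constants.)

Time was what I compared first: how long each earlier run took to bring Z to a like fraction of its charge.

| setting | violet | grey | flask |
|---|---|---|---|
| Z | 0.060 M | 0.24 M | 0.12 M |
| X | 39 mM (held) | 39 mM (held) | 39 mM (held) |
| remark | run made earlier | run made earlier |  |
| time |  |  | 12 h |
- violet (time / h: J / %, Z / %): 1.00: 11.4, 89.0; 3.00: 41.6, 56.8; 5.00: 63.5, 31.5; 8.00: 83.1, 10.7; 12.0: 89.5, 1.5; 15.0: 90.6, 0.1
- grey (time / h: J / %, Z / %): 1.00: 7.4, 93.1; 3.00: 26.8, 70.4; 5.00: 43.7, 51.6; 8.00: 63.3, 30.7; 12.0: 81.1, 9.8; 15.0: 87.2, 4.5

(readings scatter by 1 percentage point)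
- at the start none of X is in solution
- Q is what X becomes in solution
1. how much J there is at 12 h, in percent of the Z charged
2. concentration of Q in solution at 80 min, in percent of saturation
3. the change that raises the amount of J at 12 h, in percent of the Z charged most ("none" if none brings more than 2 percentage points) (delta / gamma / none)
4. amount of J at 12 h, in percent of the Z charged, after gamma
- delta: doubling the saturation concentration of X, all else as stated
- gamma: doubling the transfer coefficient of X, all else as stated

**The zero.** A plain first-order loss of Z has the same halving time at every charge, so I took that pseudo-first-order case as the zero of my scale. The halving time of a reading is the hours run divided by the number of halvings that bring Z to the fraction read. With 10.7 % of Z left, the violet run showed 2.48 h. With 9.8 % left, the grey run showed 3.58 h, longer than violet, so the stronger charge sat off the zero. If Z waits on gas arriving at a steady pace, that stretch grows in a straight line with the charge. The flask's charge lies a third of the way from violet to grey. That gave the flask a whole-run halving time, the hours from the start per halving of Z with the first slow hour counted in, of 2.85 h, and so 5.39 % of Z left at 12 h.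

**Second way.** I repeated this on the earlier pair: 31.5 % left in violet at 5.00 h showed a halving time of 3.00 h, and 30.7 % left in grey at 8.00 h showed 4.70 h. This gave the flask 3.57 h and 9.70 % left, so the two ways parted. The second one cheats: in violet the halving time read at 5.00 h was longer than the one read at 8.00 h, so a time read early overstates a later one. I kept the first. The violet run at 12.0 h read 90.9 % of the consumed Z as J, so my J was 86.0 %.

**The forecast.** It said “That points to gas-transfer limitation” and gave 87.2 % of J, between 85 % and 89 %, which is above mine. It put Q at 46 % of saturation, chose delta, and gave 89 % after gamma.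

**The result.** The flask gave 88.6 % of J, Q at 41.6 % of saturation, delta as best change with 7.1 percentage points gained, and 92.4 % after gamma, so the forecast held.

    X ⇌ Q, rate k1*(csat - [Q]) (kL = 0.870 h⁻¹)
    Z + Q → J (k = 9.80 M⁻¹ h⁻¹)
    Z → D (k = 0.0150 h⁻¹)
    2 Q → E (k = 0.280 M⁻¹ h⁻¹)

At 2.85 h, 12 h is 4.21 halvings, and the flask kept 4.41 % of Z against my 5.39 %. J stayed at 88.6 % partly through the pace of the passage of X into Q and partly through the loss of Z to D: the flask with that passage made fast gave 95.4 %, and without D it gave 94.4 %. The flask also held E, but that loss of Q made no difference to J.

Left until 30 h, the flask has 10.5 halvings at 2.85 h, which leaves 0.0678 % of Z. The computed flask held 0 % of Z and 92.9 % of J.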